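## Retrosynthetic overview

1. Licoricidin 17 ⇐ tribenzyl ether 16 (Na/NH3) ⇐ (3R)-6,3'-dibromoisoflavan 14 (double Br/Li exchange, prenyl bromide).
2. 14 ⇐ isoflavone 11 by reductase-like asymmetric transfer hydrogenation with dynamic kinetic resolution (sets C3), then ionic removal of the 4-OH.
3. 11 ⇐ flavanone 10 by a trivalent-iodine 2→3 aryl shift, the chemical copy of isoflavone synthase (key step).
4. 10 ⇐ chalcone 9 by oxa-Michael closure of ring C (the only ring built; rings A and B are bought) ⇐ acetophenone 4 + aldehyde 8.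
5. 4 ⇐ 1 (bromination ortho to OH, O-methylation, ortho-debenzylation, which places Br at the later C6); 8 ⇐ 5 (directed ortho-metalation, bromination).

Assumption: 1 and 5 are bought as the benzyl ethers (both are catalogue compounds; otherwise each is one benzylation from 2',4',6'-trihydroxyacetophenone or 2,4-dihydroxybenzaldehyde).

## Route

Step 1
Reactants: 1 ring A acetophenone [1-(2,4-bis(benzyloxy)-6-hydroxyphenyl)ethan-1-one]
Product: 2 bromophenol [1-(4,6-bis(benzyloxy)-3-bromo-2-hydroxyphenyl)ethan-1-one]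
Conditions: NBS (1.05 equiv), MeCN, 0 °C to rt
Reagents that add atoms: N-bromosuccinimide, O=C1CCC(=O)N1Br
Why: Electrophilic aromatic bromination goes ortho to the free (chelated) phenol, the strongest activator, and not to the more hindered site between the two benzyloxy groups, as is usual for 2-hydroxy-4,6-dialkoxyacetophenones.

Step 2
Reactants: 2 bromophenol
Product: 3 methyl ether [1-(4,6-bis(benzyloxy)-3-bromo-2-methoxyphenyl)ethan-1-one]
Conditions: MeI (2 equiv), K2CO3 (2.5 equiv), DMF, 45 °C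
Reagents that add atoms: iodomethane, CI
Why: Williamson O-methylation of the only free phenol fixes the oxygen next to bromine as the future 5-OMe.

Step 3
Reactants: 3 methyl ether
Product: 4 ring A ketone [1-(4-(benzyloxy)-3-bromo-6-hydroxy-2-methoxyphenyl)ethan-1-one]
Conditions: MgBr2·OEt2 (3 equiv), toluene/Et2O 4:1, 80 °C; 1 M HCl work-up
Reagents that add atoms: none
Why: Chelation-controlled ortho-debenzylation: magnesium bridges the carbonyl and the unhindered ortho benzyloxy oxygen and bromide removes that benzyl group, while the para benzyl ether and the much less labile methyl ether stay.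

Step 4
Reactants: 5 ring B aldehyde [2,4-bis(benzyloxy)benzaldehyde]
Product: 8 bromoaldehyde [2,4-bis(benzyloxy)-3-bromobenzaldehyde], via amino alkoxide 6 (not isolated), via aryllithium 7 (not isolated)
Conditions: N-methylpiperazine (1.1 equiv), n-BuLi (1.05 equiv), THF, −20 °C; add 5; then n-BuLi (2.0 equiv), −20 °C, 4 h; BrCl2CCCl2Br (2.5 equiv), −78 °C to rt; H2O
Reagents that add atoms: 1,2-dibromo-1,1,2,2-tetrachloroethane, BrC(Cl)(Cl)C(Cl)(Cl)Br
Why: Directed ortho-metalation with in situ aldehyde protection: the weakly directing α-amino alkoxide masks the CHO, the C3–H flanked by both benzyloxy groups is lithiated, and electrophilic bromination then hydrolysis returns the aldehyde.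

Step 5
Reactants: 4 ring A ketone; 8 bromoaldehyde
Product: 10 flavanone [rac-7-(benzyloxy)-2-(2,4-bis(benzyloxy)-3-bromophenyl)-6-bromo-5-methoxy-2,3-dihydro-4H-chromen-4-one], via chalcone 9 (not isolated)
Conditions: KOH (6 equiv), EtOH/THF 3:1, rt, 24 h; then AcOH to pH 6, NaOAc (5 equiv), EtOH, reflux, 12 h
Reagents that add atoms: none
Why: Claisen–Schmidt condensation followed by oxa-Michael ring closure (chalcone–flavanone isomerisation), which the 6'-methoxy group drives to the flavanone by twisting the enone; the C2 centre is racemic and is destroyed in step 6.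

Step 6
Reactants: 10 flavanone
Product: 11 isoflavone [7-(benzyloxy)-3-(2,4-bis(benzyloxy)-3-bromophenyl)-6-bromo-5-methoxy-4H-chromen-4-one]
Conditions: PhI(OH)OTs (1.3 equiv), MeCN, 80 °C, 2 h
Reagents that add atoms: none
Why: Oxidative 1,2-aryl migration with trivalent iodine: the enol is iodinated at C3, the electron-rich 2,4-dialkoxyaryl group anti to the C–I bond shifts from C2 to C3 as PhI leaves, and the O1-stabilised C2 cation loses a proton to give the isoflavone.

Step 7
Reactants: 11 isoflavone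
Product: 14 dibromoisoflavan [(3R)-7-(benzyloxy)-3-(2,4-bis(benzyloxy)-3-bromophenyl)-6-bromo-5-methoxy-3,4-dihydro-2H-chromene], via isoflavanone 12 (not isolated), via cis-isoflavan-4-ol 13 (not isolated)
Conditions: RuCl(p-cymene)[(R,R)-TsDPEN] (5 mol %), HCO2H/Et3N 5:2, EtOAc, 40 °C, 36 h; evaporate; then Et3SiH (5 equiv), CF3CO2H (10 equiv), CH2Cl2, −20 to 0 °C
Reagents that add atoms: none
Why: Noyori–Ikariya asymmetric transfer hydrogenation with dynamic kinetic resolution: hydride 1,4-addition gives 12, which racemises by enolisation while the (R,R)-catalyst reduces the (3R)-ketone fastest to cis-(3R,4R)-13 (setting C3), and ionic hydrogenation then removes the 4-OH through the 5-OMe/7-OBn-stabilised benzylic cation without touching C3.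

Step 8
Reactants: 14 dibromoisoflavan
Product: 16 diprenyl tribenzyl ether [(3R)-7-(benzyloxy)-3-(2,4-bis(benzyloxy)-3-(3-methylbut-2-en-1-yl)phenyl)-5-methoxy-6-(3-methylbut-2-en-1-yl)-3,4-dihydro-2H-chromene], via dilithio isoflavan 15 (not isolated)
Conditions: t-BuLi (4.4 equiv), THF, −78 °C, 20 min; CuBr·SMe2 (20 mol %), prenyl bromide (3 equiv), −78 to 0 °C
Reagents that add atoms: prenyl bromide (1-bromo-3-methylbut-2-ene), CC(C)=CCBr
Why: Double bromine–lithium exchange outruns any deprotonation at −78 °C, each aryllithium is held by two flanking alkoxy groups, and copper-catalysed SN2 allylic substitution gives the linear prenyl arenes; C3–H is far too weakly acidic to epimerise.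

Step 9
Reactants: 16 diprenyl tribenzyl ether
Product: 17 licoricidin [4-((3R)-7-hydroxy-5-methoxy-6-(3-methylbut-2-en-1-yl)-3,4-dihydro-2H-chromen-3-yl)-2-(3-methylbut-2-en-1-yl)benzene-1,3-diol]
Conditions: Na (excess), NH3(l)/THF, −78 °C, 10 min; NH4Cl
Reagents that add atoms: none
Why: Dissolving-metal (Birch-type) cleavage of the three aryl benzyl ethers gives phenoxides that resist ring reduction, while the isolated trisubstituted alkenes, the aryl methyl ether and the chroman are inert, and the absence of acid avoids prenyl-to-phenol cyclisation.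

## Compound list

1 | 1-[2,4-bis(benzyloxy)-6-hydroxyphenyl]ethan-1-one | CC(=O)c1c(O)cc(OCc2ccccc2)cc1OCc1ccccc1 | starting material
2 | 1-[4,6-bis(benzyloxy)-3-bromo-2-hydroxyphenyl]ethan-1-one | CC(=O)c1c(O)c(Br)c(OCc2ccccc2)cc1OCc1ccccc1 | intermediate
3 | 1-[4,6-bis(benzyloxy)-3-bromo-2-methoxyphenyl]ethan-1-one | CC(=O)c1c(OC)c(Br)c(OCc2ccccc2)cc1OCc1ccccc1 | intermediate
4 | 1-[4-(benzyloxy)-3-bromo-6-hydroxy-2-methoxyphenyl]ethan-1-one | CC(=O)c1c(OC)c(Br)c(OCc2ccccc2)cc1O | intermediate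
5 | 2,4-bis(benzyloxy)benzaldehyde | O=Cc1ccc(OCc2ccccc2)cc1OCc1ccccc1 | starting material
6 | lithium [2,4-bis(benzyloxy)phenyl](4-methylpiperazin-1-yl)methanolate | [Li+].[O-]C(N1CCN(C)CC1)c1ccc(OCc2ccccc2)cc1OCc1ccccc1 | intermediate (not isolated)
7 | lithium [2,4-bis(benzyloxy)-3-lithiophenyl](4-methylpiperazin-1-yl)methanolate | [Li+].[O-]C(N1CCN(C)CC1)c1ccc(OCc2ccccc2)c([Li])c1OCc1ccccc1 | intermediate (not isolated)
8 | 2,4-bis(benzyloxy)-3-bromobenzaldehyde | O=Cc1ccc(OCc2ccccc2)c(Br)c1OCc1ccccc1 | intermediate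
9 | (E)-1-[4-(benzyloxy)-3-bromo-6-hydroxy-2-methoxyphenyl]-3-[2,4-bis(benzyloxy)-3-bromophenyl]prop-2-en-1-one | COc1c(Br)c(OCc2ccccc2)cc(O)c1C(=O)/C=C/c1ccc(OCc2ccccc2)c(Br)c1OCc1ccccc1 | intermediate (not isolated)
10 | rac-7-(benzyloxy)-2-[2,4-bis(benzyloxy)-3-bromophenyl]-6-bromo-5-methoxy-2,3-dihydro-4H-chromen-4-one | COc1c(Br)c(OCc3ccccc3)cc2OC(CC(=O)c12)c1ccc(OCc3ccccc3)c(Br)c1OCc1ccccc1 | intermediate
11 | 7-(benzyloxy)-3-[2,4-bis(benzyloxy)-3-bromophenyl]-6-bromo-5-methoxy-4H-chromen-4-one | COc1c(Br)c(OCc3ccccc3)cc2occ(-c3ccc(OCc4ccccc4)c(Br)c3OCc3ccccc3)c(=O)c12 | intermediate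
12 | 7-(benzyloxy)-3-[2,4-bis(benzyloxy)-3-bromophenyl]-6-bromo-5-methoxy-2,3-dihydro-4H-chromen-4-one (racemising at C3) | COc1c(Br)c(OCc3ccccc3)cc2OCC(c3ccc(OCc4ccccc4)c(Br)c3OCc3ccccc3)C(=O)c12 | intermediate (not isolated)
13 | (3R,4R)-7-(benzyloxy)-3-[2,4-bis(benzyloxy)-3-bromophenyl]-6-bromo-5-methoxy-3,4-dihydro-2H-chromen-4-ol (cis) | COc1c(Br)c(OCc3ccccc3)cc2c1[C@H](O)[C@H](c1ccc(OCc3ccccc3)c(Br)c1OCc1ccccc1)CO2 | intermediate (not isolated)
14 | (3R)-7-(benzyloxy)-3-[2,4-bis(benzyloxy)-3-bromophenyl]-6-bromo-5-methoxy-3,4-dihydro-2H-chromene | COc1c(Br)c(OCc3ccccc3)cc2c1C[C@H](c1ccc(OCc3ccccc3)c(Br)c1OCc1ccccc1)CO2 | intermediate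
15 | (3R)-7-(benzyloxy)-3-[2,4-bis(benzyloxy)-3-lithiophenyl]-6-lithio-5-methoxy-3,4-dihydro-2H-chromene | COc1c([Li])c(OCc3ccccc3)cc2c1C[C@H](c1ccc(OCc3ccccc3)c([Li])c1OCc1ccccc1)CO2 | intermediate (not isolated)
16 | (3R)-7-(benzyloxy)-3-[2,4-bis(benzyloxy)-3-(3-methylbut-2-en-1-yl)phenyl]-5-methoxy-6-(3-methylbut-2-en-1-yl)-3,4-dihydro-2H-chromene | COc1c(CC=C(C)C)c(OCc3ccccc3)cc2c1C[C@H](c1ccc(OCc3ccccc3)c(CC=C(C)C)c1OCc1ccccc1)CO2 | intermediate
17 | licoricidin, (3R)-2',4',7-trihydroxy-5-methoxy-6,3'-diprenylisoflavan | COc1c(CC=C(C)C)c(O)cc2c1C[C@H](c1ccc(O)c(CC=C(C)C)c1O)CO2 | target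

## Count and risks

Total step count: 9. Longest linear sequence: 8 steps (steps 1, 2, 3, 5, 6, 7, 8, 9).

Most likely to fail, first: step 6. The flavanone may instead be dehydrogenated to the flavone, or the activated ring B may be attacked by the iodine reagent. The fallback moves the aryl shift to the open-chain stage. It sets out from chalcone 9, isolated by stopping step 5 after the KOH stage. Treatment of 9 with PhI(OAc)2 and TsOH in MeOH/HC(OMe)3 at room temperature gives the aryl-shifted keto acetal 1-[4-(benzyloxy)-3-bromo-6-hydroxy-2-methoxyphenyl]-2-[2,4-bis(benzyloxy)-3-bromophenyl]-3,3-dimethoxypropan-1-one F1. Warming F1 with catalytic HCl in MeOH closes ring C with loss of methanol, and the route is rejoined at isoflavone 11.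

Second: step 7. The 5-methoxy group and the ortho-benzyloxy aryl group crowd the ketone, so the transfer hydrogenation may be slow or poorly selective. In the acid stage the C4 cation may lose H3 (racemising through the isoflav-3-ene) or be trapped by the 2'-benzyloxy oxygen. The fallback replaces ketone-based stereocontrol by alkene hydrogenation and sets out from 11. NaBH4 in THF/EtOH gives the racemic isoflavan-4-ol F2 as a cis/trans mixture. TsOH in toluene at 80 °C dehydrates it to the isoflav-3-ene 7-(benzyloxy)-3-[2,4-bis(benzyloxy)-3-bromophenyl]-6-bromo-5-methoxy-2H-chromene F3. Asymmetric hydrogenation of F3 with [Ir(cod){(S)-t-Bu-PHOX}]B[3,5-(CF3)2C6H3]4 under H2 (50 bar, CH2Cl2) then sets C3; the ligand enantiomer is fixed by a test run. Aryl bromides and benzyl ethers survive this homogeneous catalyst, and the route is rejoined at 14.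

Third: step 8. The ortho-lithio benzyl ethers may undergo anion translocation and Wittig rearrangement, or the second exchange may be incomplete. The fallback avoids organolithiums and sets out from 14. Stille coupling with allyltributylstannane (zerovalent palladium catalyst Pd[P(t-Bu)3]2, CsF, dioxane, 100 °C) gives the diallyl compound (3R)-6-allyl-7-(benzyloxy)-3-[3-allyl-2,4-bis(benzyloxy)phenyl]-5-methoxy-3,4-dihydro-2H-chromene F4. Cross-metathesis of F4 with 2-methyl-2-butene, using the second-generation Grubbs catalyst RuCl2(=CHPh)(PCy3)(H2IMes) in CH2Cl2 at 40 °C, turns both allyl groups into prenyl groups, and the route is rejoined at 16.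

## Further compounds

F1 | step 6 | 1-[4-(benzyloxy)-3-bromo-6-hydroxy-2-methoxyphenyl]-2-[2,4-bis(benzyloxy)-3-bromophenyl]-3,3-dimethoxypropan-1-one (racemic) | COc1c(Br)c(OCc2ccccc2)cc(O)c1C(=O)C(C(OC)OC)c1ccc(OCc2ccccc2)c(Br)c1OCc1ccccc1
F2 | step 7 | 7-(benzyloxy)-3-[2,4-bis(benzyloxy)-3-bromophenyl]-6-bromo-5-methoxy-3,4-dihydro-2H-chromen-4-ol (racemic, cis/trans mixture) | COc1c(Br)c(OCc3ccccc3)cc2c1C(O)C(c1ccc(OCc3ccccc3)c(Br)c1OCc1ccccc1)CO2
F3 | step 7 | 7-(benzyloxy)-3-[2,4-bis(benzyloxy)-3-bromophenyl]-6-bromo-5-methoxy-2H-chromene | COc1c(Br)c(OCc3ccccc3)cc2c1C=C(c1ccc(OCc3ccccc3)c(Br)c1OCc1ccccc1)CO2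
F4 | step 8 | (3R)-6-allyl-7-(benzyloxy)-3-[3-allyl-2,4-bis(benzyloxy)phenyl]-5-methoxy-3,4-dihydro-2H-chromene | COc1c(CC=C)c(OCc3ccccc3)cc2c1C[C@H](c1ccc(OCc3ccccc3)c(CC=C)c1OCc1ccccc1)CO2
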